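**Assumption:** (2R,3R)-1,2:3,4-diepoxybutane (1) and trimethyl(but-3-en-1-yn-1-yl)silane (21) are taken as catalogue chemicals; C-numbers in the text are the C1–C15 chain numbers of the target (C1 = alkyne CH, C15 = ethyl CH3).

**Retrosynthetic overview**
1. Target 23 ⇐ fluoride desilylation ⇐ Z-enyne cross-metathesis of the C6-allyl oxocane triacetate 20.
2. Oxocane 20 ⇐ ring expansion (5 → 8) of oxolane 15: the ring oxygen opens the C12–C13 cis-oxirane, and the C10 acetate then cuts the old O–C9 bond of the bicyclic oxonium ion.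
3. Oxolane 15 ⇐ rhenium syn-oxidative cyclisation of hydroxy-alkene 13, which sets C9 and C10.
4. 13 ⇐ vinyl Grignard, silylation, Lindlar ⇐ alkynol 9 ⇐ epoxy-alkyne 8 + diepoxide 1; 8 ⇐ 1 + MeMgBr + ethynyltrimethylsilane.
5. Ring order: oxolane first, then oxocane by expansion; C6, C7, C12 and C13 all come from the single chiral diepoxide 1.

**Step 1**
Reactants: 1 (2R,3R)-1,2:3,4-diepoxybutane (3 equiv); 2 methylmagnesium bromide
Product: 4 (1R)-1-[(2R)-oxiran-2-yl]propyl methanesulfonate, via bromomagnesium alkoxide 3 (not isolated)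
Conditions: MeMgBr, CuI (10 mol%), THF, −40 °C; then MsCl, −40 → 0 °C
Reagents that add atoms: methanesulfonyl chloride, CS(=O)(=O)Cl
Why: Copper-catalysed Grignard opening (SN2) at a terminal CH2 of C2-symmetric 1 (both oxiranes are equivalent, excess 1 limits double opening) followed by O-sulfonylation of the alkoxide; C12 and C13 keep the configuration of 1.

**Step 2**
Reactants: 4 (1R)-1-[(2R)-oxiran-2-yl]propyl methanesulfonate; 5 ethynyltrimethylsilane
Product: 8 (2S,3R)-2-ethyl-3-(prop-2-yn-1-yl)oxirane, via hydroxy mesylate 6 (not isolated), via silylated epoxy alkyne 7 (not isolated)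
Conditions: 5, n-BuLi, THF, −78 °C; BF3·OEt2; 4, −78 °C; then K2CO3, MeOH, 0 °C → rt
Reagents that add atoms: none
Why: Yamaguchi alkynylation (lithium acetylide/BF3) at the oxirane CH2, then the C12 alkoxide displaces the C13 mesylate with inversion (intramolecular Williamson reaction, giving the cis-oxirane) and methanolysis cleaves the C–Si bond.

**Step 3**
Reactants: 8 (2S,3R)-2-ethyl-3-(prop-2-yn-1-yl)oxirane; 1 (2R,3R)-1,2:3,4-diepoxybutane (3 equiv)
Product: 9 (1R)-5-[(2R,3S)-3-ethyloxiran-2-yl]-1-[(2R)-oxiran-2-yl]pent-3-yn-1-ol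
Conditions: 8, n-BuLi (1.0 equiv), THF, −78 °C; BF3·OEt2; 1, −78 °C
Reagents that add atoms: none
Why: Second Yamaguchi alkynylation, in which the acetylide/BF3 opens one terminal oxirane of 1 at CH2 much faster than it could attack the cis-disubstituted oxirane of 8; C6 and C7 come unchanged from 1.

**Step 4**
Reactants: 9 (1R)-5-[(2R,3S)-3-ethyloxiran-2-yl]-1-[(2R)-oxiran-2-yl]pent-3-yn-1-ol
Product: 10 (1R,3Z)-5-[(2R,3S)-3-ethyloxiran-2-yl]-1-[(2R)-oxiran-2-yl]pent-3-en-1-ol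
Conditions: H2 (1 atm), Pd/CaCO3/Pb(OAc)2 (Lindlar catalyst), quinoline, EtOAc, rt
Reagents that add atoms: none
Why: Lindlar semi-hydrogenation gives the Z-alkene by syn addition of H2 and leaves both oxiranes untouched.

**Step 5**
Reactants: 10 (1R,3Z)-5-[(2R,3S)-3-ethyloxiran-2-yl]-1-[(2R)-oxiran-2-yl]pent-3-en-1-ol
Product: 11 tert-butyl{[(1R,3Z)-5-[(2R,3S)-3-ethyloxiran-2-yl]-1-[(2R)-oxiran-2-yl]pent-3-en-1-yl]oxy}dimethylsilane
Conditions: TBSCl, imidazole, DMF, rt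
Reagents that add atoms: tert-butyldimethylsilyl chloride, CC(C)(C)[Si](C)(C)Cl
Why: Standard silyl ether formation masks the C7 hydroxyl, which must stay distinct from the hydroxyls that are later acetylated.

**Step 6**
Reactants: 11 tert-butyl{[(1R,3Z)-5-[(2R,3S)-3-ethyloxiran-2-yl]-1-[(2R)-oxiran-2-yl]pent-3-en-1-yl]oxy}dimethylsilane; 12 vinylmagnesium bromide
Product: 13 (4R,5R,7Z)-5-{[tert-butyl(dimethyl)silyl]oxy}-9-[(2R,3S)-3-ethyloxiran-2-yl]nona-1,7-dien-4-ol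
Conditions: vinylMgBr, CuI (10 mol%), THF, −40 °C; aq. NH4Cl quench at −40 °C
Reagents that add atoms: none
Why: Copper-catalysed Grignard opening at the terminal oxirane CH2 (the internal cis-oxirane is inert at −40 °C) frees the C6 hydroxyl with retention; the cold quench avoids 1,2-silyl migration.

**Step 7**
Reactants: 13 (4R,5R,7Z)-5-{[tert-butyl(dimethyl)silyl]oxy}-9-[(2R,3S)-3-ethyloxiran-2-yl]nona-1,7-dien-4-ol
Product: 14 (1R)-1-[(2S,4R,5R)-4-{[tert-butyl(dimethyl)silyl]oxy}-5-(prop-2-en-1-yl)oxolan-2-yl]-2-[(2R,3S)-3-ethyloxiran-2-yl]ethan-1-ol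
Conditions: Re2O7, 2,6-lutidine, CH2Cl2, rt
Reagents that add atoms: dirhenium heptoxide (oxygen donor), O=[Re](=O)(=O)O[Re](=O)(=O)=O
Why: Kennedy syn-oxidative cyclisation, in which the perrhenate ester of the C6 hydroxyl (heptavalent rhenium) adds across the bishomoallylic Z-alkene in a syn fashion (erythro C9/C10, so C10 is R) and sterically prefers the 2,5-trans oxolane (C9 is S); the allyl group cannot cyclise.

**Step 8**
Reactants: 14 (1R)-1-[(2S,4R,5R)-4-{[tert-butyl(dimethyl)silyl]oxy}-5-(prop-2-en-1-yl)oxolan-2-yl]-2-[(2R,3S)-3-ethyloxiran-2-yl]ethan-1-ol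
Product: 15 (1R)-1-[(2S,4R,5R)-4-{[tert-butyl(dimethyl)silyl]oxy}-5-(prop-2-en-1-yl)oxolan-2-yl]-2-[(2R,3S)-3-ethyloxiran-2-yl]ethyl acetate
Conditions: Ac2O, pyridine, DMAP (cat.), CH2Cl2, rt
Reagents that add atoms: acetic anhydride, CC(=O)OC(C)=O
Why: Plain acetylation installs the C10 acetate, which is both a target substituent and the participating group for the next step.

**Step 9**
Reactants: 15 (1R)-1-[(2S,4R,5R)-4-{[tert-butyl(dimethyl)silyl]oxy}-5-(prop-2-en-1-yl)oxolan-2-yl]-2-[(2R,3S)-3-ethyloxiran-2-yl]ethyl acetate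
Product: 20 (2R,3R,5R,6R,8S)-8-[(1S)-1-acetoxypropyl]-3-{[tert-butyl(dimethyl)silyl]oxy}-2-(prop-2-en-1-yl)oxocane-5,6-diyl diacetate, via bicyclic oxonium zwitterion 16 (not isolated), via dioxolanylium zwitterion 17 (not isolated), via 5-hydroxy 6-acetate 18 (not isolated), via 5-acetate 6-hydroxy 19 (not isolated)
Conditions: BF3·OEt2, CH2Cl2, −78 → −40 °C; H2O/THF, 0 °C; then Ac2O, pyridine, DMAP, rt
Reagents that add atoms: water, O; acetic anhydride, CC(=O)OC(C)=O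
Why: Proposed new method: BF3 activates the cis-oxirane and the oxolane oxygen, three atoms from C12, opens it 5-exo with inversion at C12 (an ether is a better n-donor than the ester carbonyl, which would need a 6-exo attack) to give a 1-oxoniabicyclo[3.3.0]octane, whose O–C9 bond is then displaced with inversion at C9 by the anti-disposed C10 acetoxy group (1,2-acyloxy participation, dioxolanylium ion), so the five-membered ring becomes the eight-membered one; oxirane strain release makes this irreversible, water opens the dioxolanylium ion and acetylation converges the hydroxy acetates; the closest known reactions are the bromonium-induced oxolane-to-oxocane ring expansion terminated by a neighbouring carbonate and Lewis-acid epoxide opening by ether oxygen, but an epoxide trigger with acetate termination has not been shown.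

**Step 10**
Reactants: 20 (2R,3R,5R,6R,8S)-8-[(1S)-1-acetoxypropyl]-3-{[tert-butyl(dimethyl)silyl]oxy}-2-(prop-2-en-1-yl)oxocane-5,6-diyl diacetate; 21 trimethyl(but-3-en-1-yn-1-yl)silane (4 equiv)
Product: 22 (2R,3R,5R,6R,8S)-8-[(1S)-1-acetoxypropyl]-3-{[tert-butyl(dimethyl)silyl]oxy}-2-[(2Z)-5-(trimethylsilyl)pent-2-en-4-yn-1-yl]oxocane-5,6-diyl diacetate
Conditions: second-generation Grubbs catalyst [RuCl2(=CHPh)(H2IMes)(PCy3)] (10 mol%), CH2Cl2, 40 °C
Reagents that add atoms: none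
Why: Cross-metathesis of a terminal alkene with a conjugated silyl enyne, which is known to favour the Z-enyne; the minor E isomer is removed by chromatography.

**Step 11**
Reactants: 22 (2R,3R,5R,6R,8S)-8-[(1S)-1-acetoxypropyl]-3-{[tert-butyl(dimethyl)silyl]oxy}-2-[(2Z)-5-(trimethylsilyl)pent-2-en-4-yn-1-yl]oxocane-5,6-diyl diacetate
Product: 23 (2R,3R,5R,6R,8S)-8-[(1S)-1-acetoxypropyl]-3-hydroxy-2-[(2Z)-pent-2-en-4-yn-1-yl]oxocane-5,6-diyl diacetate (target)
Conditions: TBAF, AcOH (1:1), THF, 0 °C → rt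
Reagents that add atoms: none
Why: Fluoride cleaves both the C(sp)–Si and the O–Si bond in one operation, and the acetic acid buffer prevents acetyl migration to the freed C7 hydroxyl.

**Compound list**
1 | (2R,3R)-1,2:3,4-diepoxybutane | C1O[C@H]1[C@H]2CO2 | starting material
2 | methylmagnesium bromide | C[Mg]Br | starting material
3 | bromomagnesium (1R)-1-[(2R)-oxiran-2-yl]propan-1-olate | C1O[C@H]1[C@H](O[Mg]Br)CC | intermediate
4 | (1R)-1-[(2R)-oxiran-2-yl]propyl methanesulfonate | C1O[C@H]1[C@H](OS(C)(=O)=O)CC | intermediate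
5 | ethynyltrimethylsilane | C#C[Si](C)(C)C | starting material
6 | (3R,4R)-4-hydroxy-7-(trimethylsilyl)hept-6-yn-3-yl methanesulfonate | C[Si](C)(C)C#CC[C@@H](O)[C@H](OS(C)(=O)=O)CC | intermediate
7 | trimethyl{3-[(2R,3S)-3-ethyloxiran-2-yl]prop-1-yn-1-yl}silane | C[Si](C)(C)C#CC[C@H]1O[C@H]1CC | intermediate
8 | (2S,3R)-2-ethyl-3-(prop-2-yn-1-yl)oxirane | C#CC[C@H]1O[C@H]1CC | intermediate
9 | (1R)-5-[(2R,3S)-3-ethyloxiran-2-yl]-1-[(2R)-oxiran-2-yl]pent-3-yn-1-ol | C1O[C@H]1[C@H](O)CC#CC[C@H]2O[C@H]2CC | intermediate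
10 | (1R,3Z)-5-[(2R,3S)-3-ethyloxiran-2-yl]-1-[(2R)-oxiran-2-yl]pent-3-en-1-ol | C1O[C@H]1[C@H](O)C/C=C\C[C@H]2O[C@H]2CC | intermediate
11 | tert-butyl{[(1R,3Z)-5-[(2R,3S)-3-ethyloxiran-2-yl]-1-[(2R)-oxiran-2-yl]pent-3-en-1-yl]oxy}dimethylsilane | C1O[C@H]1[C@H](O[Si](C)(C)C(C)(C)C)C/C=C\C[C@H]2O[C@H]2CC | intermediate
12 | vinylmagnesium bromide | C=C[Mg]Br | starting material
13 | (4R,5R,7Z)-5-{[tert-butyl(dimethyl)silyl]oxy}-9-[(2R,3S)-3-ethyloxiran-2-yl]nona-1,7-dien-4-ol | C=CC[C@@H](O)[C@H](O[Si](C)(C)C(C)(C)C)C/C=C\C[C@H]1O[C@H]1CC | intermediate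
14 | (1R)-1-[(2S,4R,5R)-4-{[tert-butyl(dimethyl)silyl]oxy}-5-(prop-2-en-1-yl)oxolan-2-yl]-2-[(2R,3S)-3-ethyloxiran-2-yl]ethan-1-ol | C=CC[C@@H]1[C@H](O[Si](C)(C)C(C)(C)C)C[C@H](O1)[C@H](O)C[C@H]2O[C@H]2CC | intermediate
15 | (1R)-1-[(2S,4R,5R)-4-{[tert-butyl(dimethyl)silyl]oxy}-5-(prop-2-en-1-yl)oxolan-2-yl]-2-[(2R,3S)-3-ethyloxiran-2-yl]ethyl acetate | C=CC[C@@H]1[C@H](O[Si](C)(C)C(C)(C)C)C[C@H](O1)[C@H](OC(C)=O)C[C@H]2O[C@H]2CC | intermediate
16 | bicyclic oxonium zwitterion (1-oxoniabicyclo[3.3.0]octane, O+ bonded to C6, C9 and C12; C13–O–BF3 borate) | C=CC[C@@H]1[C@H](O[Si](C)(C)C(C)(C)C)C[C@@H]2[O+]1[C@@H](C[C@H]2OC(C)=O)[C@@H](O[B-](F)(F)F)CC | intermediate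
17 | dioxolanylium zwitterion (2-methyl-1,3-dioxolan-2-ylium fused at C9/C10 of the oxocane; C13–O–BF3 borate) | C=CC[C@@H]1[C@H](O[Si](C)(C)C(C)(C)C)C[C@H]2OC(C)=[O+][C@@H]2C[C@H](O1)[C@@H](O[B-](F)(F)F)CC | intermediate
18 | 5-hydroxy 6-acetate: (2R,3R,5R,6R,8S)-3-{[tert-butyl(dimethyl)silyl]oxy}-5-hydroxy-8-[(1S)-1-hydroxypropyl]-2-(prop-2-en-1-yl)oxocan-6-yl acetate | C=CC[C@@H]1[C@H](O[Si](C)(C)C(C)(C)C)C[C@@H](O)[C@H](OC(C)=O)C[C@H](O1)[C@@H](O)CC | intermediate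
19 | 5-acetate 6-hydroxy: (2R,3R,5R,6R,8S)-3-{[tert-butyl(dimethyl)silyl]oxy}-6-hydroxy-8-[(1S)-1-hydroxypropyl]-2-(prop-2-en-1-yl)oxocan-5-yl acetate | C=CC[C@@H]1[C@H](O[Si](C)(C)C(C)(C)C)C[C@@H](OC(C)=O)[C@H](O)C[C@H](O1)[C@@H](O)CC | intermediate
20 | (2R,3R,5R,6R,8S)-8-[(1S)-1-acetoxypropyl]-3-{[tert-butyl(dimethyl)silyl]oxy}-2-(prop-2-en-1-yl)oxocane-5,6-diyl diacetate | C=CC[C@@H]1[C@H](O[Si](C)(C)C(C)(C)C)C[C@@H](OC(C)=O)[C@H](OC(C)=O)C[C@H](O1)[C@@H](OC(C)=O)CC | intermediate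
21 | trimethyl(but-3-en-1-yn-1-yl)silane | C=CC#C[Si](C)(C)C | starting material
22 | (2R,3R,5R,6R,8S)-8-[(1S)-1-acetoxypropyl]-3-{[tert-butyl(dimethyl)silyl]oxy}-2-[(2Z)-5-(trimethylsilyl)pent-2-en-4-yn-1-yl]oxocane-5,6-diyl diacetate | C[Si](C)(C)C#C/C=C\C[C@@H]1[C@H](O[Si](C)(C)C(C)(C)C)C[C@@H](OC(C)=O)[C@H](OC(C)=O)C[C@H](O1)[C@@H](OC(C)=O)CC | intermediate
23 | (2R,3R,5R,6R,8S)-8-[(1S)-1-acetoxypropyl]-3-hydroxy-2-[(2Z)-pent-2-en-4-yn-1-yl]oxocane-5,6-diyl diacetate | C#C/C=C\C[C@H]1O[C@H]([C@H](CC)OC(C)=O)C[C@@H](OC(C)=O)[C@H](OC(C)=O)C[C@H]1O | target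

**Totals**
Total step count: 11. Longest linear sequence: 11 (1 → 4 → 8 → 9 → 10 → 11 → 13 → 14 → 15 → 20 → 22 → 23).

**Three steps most likely to fail**

Step 9 (proposed new ring expansion). The risks are that the acetate carbonyl attacks the activated oxirane itself (6-exo), or that the oxonium ion is opened at C12 or C6 and the oxolane is kept. The fallback uses known chemistry, sets out from 13 and comes back at 20, leaving out steps 7 to 9. Heating 13 with Eu(fod)3 (trivalent europium) in toluene at 110 °C brings about the lanthanide-promoted 8-exo hydroxy-epoxide cyclisation that is established for Laurencia oxocenes. The Z-alkene preorganises the chain and the C6 hydroxyl opens the oxirane at C12 with inversion, giving the oxocene alcohol (1S)-1-[(2S,4Z,7R,8R)-7-{[tert-butyl(dimethyl)silyl]oxy}-8-(prop-2-en-1-yl)-3,6,7,8-tetrahydro-2H-oxocin-2-yl]propan-1-ol F1. Ac2O/pyridine gives its acetate F2. Dimethyldioxirane in acetone epoxidises the ring alkene from the face away from the silyloxy group to the (9R,10S)-epoxide F3. CsOAc/AcOH in DMF at 80 °C opens it at C10 with inversion to the 5-hydroxy 6-acetate F4, and Ac2O/pyridine/DMAP gives 20. Face and site selectivity in the last two operations are substrate-controlled only, so the isomeric trans-diacetate has to be removed by chromatography.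

Step 7 (rhenium oxidative cyclisation). The risks are acid damage to the cis-oxirane and incomplete trans selectivity. The fallback sets out from 13 and comes back at 15, with 14 formed on the way. Mukaiyama aerobic oxidative cyclisation with Co(modp)2 (divalent cobalt; modp = 1-morpholinocarbamoyl-4,4-dimethylpentane-1,3-dionate, catalytic), O2, t-BuOOH (catalytic) in i-PrOH at 55 °C gives the 2,5-trans oxolane through a radical pathway, as a mixture of 14 and its C10 epimer (1S)-1-[(2S,4R,5R)-4-{[tert-butyl(dimethyl)silyl]oxy}-5-(prop-2-en-1-yl)oxolan-2-yl]-2-[(2R,3S)-3-ethyloxiran-2-yl]ethan-1-ol F5. After separation, 14 goes through step 8, and F5 is converted into the same acetate 15 by a Mitsunobu reaction with AcOH (PPh3, DIAD, THF), which acetylates with inversion.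

Step 10 (Z-selective enyne cross-metathesis). The risks are a low Z/E ratio and homodimerisation. The fallback sets out from 20 and comes back at 22. Oxidative cleavage of the allyl group (OsO4 catalytic, NaIO4, 2,6-lutidine, dioxane–water) gives the aldehyde (2R,3R,5R,6R,8S)-8-[(1S)-1-acetoxypropyl]-3-{[tert-butyl(dimethyl)silyl]oxy}-2-(2-oxoethyl)oxocane-5,6-diyl diacetate F6. Stork–Zhao olefination (Ph3P=CHI from (iodomethyl)triphenylphosphonium iodide and NaHMDS, THF–HMPA, −78 °C) gives the (Z)-vinyl iodide (2R,3R,5R,6R,8S)-8-[(1S)-1-acetoxypropyl]-3-{[tert-butyl(dimethyl)silyl]oxy}-2-[(2Z)-3-iodoprop-2-en-1-yl]oxocane-5,6-diyl diacetate F7. Sonogashira coupling with 5 (Pd(PPh3)4, zerovalent palladium; CuI; Et3N) gives 22 with retention of the Z geometry.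

**Further compounds**
F1 | step 9 | (1S)-1-[(2S,4Z,7R,8R)-7-{[tert-butyl(dimethyl)silyl]oxy}-8-(prop-2-en-1-yl)-3,6,7,8-tetrahydro-2H-oxocin-2-yl]propan-1-ol | C=CC[C@@H]1[C@H](O[Si](C)(C)C(C)(C)C)C/C=C\C[C@H](O1)[C@@H](O)CC
F2 | step 9 | (1S)-1-[(2S,4Z,7R,8R)-7-{[tert-butyl(dimethyl)silyl]oxy}-8-(prop-2-en-1-yl)-3,6,7,8-tetrahydro-2H-oxocin-2-yl]propyl acetate | C=CC[C@@H]1[C@H](O[Si](C)(C)C(C)(C)C)C/C=C\C[C@H](O1)[C@@H](OC(C)=O)CC
F3 | step 9 | (9R,10S)-9,10-epoxide of F2 (oxirane on the ring face opposite to the silyloxy group) | C=CC[C@@H]1[C@H](O[Si](C)(C)C(C)(C)C)C[C@H]2O[C@H]2C[C@H](O1)[C@@H](OC(C)=O)CC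
F4 | step 9 | (2R,3R,5R,6R,8S)-8-[(1S)-1-acetoxypropyl]-3-{[tert-butyl(dimethyl)silyl]oxy}-5-hydroxy-2-(prop-2-en-1-yl)oxocan-6-yl acetate | C=CC[C@@H]1[C@H](O[Si](C)(C)C(C)(C)C)C[C@@H](O)[C@H](OC(C)=O)C[C@H](O1)[C@@H](OC(C)=O)CC
F5 | step 7 | (1S)-1-[(2S,4R,5R)-4-{[tert-butyl(dimethyl)silyl]oxy}-5-(prop-2-en-1-yl)oxolan-2-yl]-2-[(2R,3S)-3-ethyloxiran-2-yl]ethan-1-ol | C=CC[C@@H]1[C@H](O[Si](C)(C)C(C)(C)C)C[C@H](O1)[C@@H](O)C[C@H]2O[C@H]2CC
F6 | step 10 | (2R,3R,5R,6R,8S)-8-[(1S)-1-acetoxypropyl]-3-{[tert-butyl(dimethyl)silyl]oxy}-2-(2-oxoethyl)oxocane-5,6-diyl diacetate | O=CC[C@@H]1[C@H](O[Si](C)(C)C(C)(C)C)C[C@@H](OC(C)=O)[C@H](OC(C)=O)C[C@H](O1)[C@@H](OC(C)=O)CC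
F7 | step 10 | (2R,3R,5R,6R,8S)-8-[(1S)-1-acetoxypropyl]-3-{[tert-butyl(dimethyl)silyl]oxy}-2-[(2Z)-3-iodoprop-2-en-1-yl]oxocane-5,6-diyl diacetate | I/C=C\C[C@@H]1[C@H](O[Si](C)(C)C(C)(C)C)C[C@@H](OC(C)=O)[C@H](OC(C)=O)C[C@H](O1)[C@@H](OC(C)=O)CC
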